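Conventions: TBS = tert-butyldimethylsilyl, TIPS = triisopropylsilyl. The oxane is numbered O1, C2 (carbon bearing the arylethyl chain), C4 (carbon bearing ring A), C6 (carbon bearing the aryl group; the acetal carbon in earlier intermediates). Ring A is numbered C1' (acyl), C2' (OH), C3' (oxanyl), C4' (OH), C5' (H), C6' (OMe).

## Structural features

The target is a chalcone–diarylheptanoid hybrid: ring A, a phloroglucinol unit with OMe at C6', OH at C2' and C4' and H at C5', carries an (E)-4-hydroxycinnamoyl group at C1' and, at C3' between the two hydroxyl groups, C4 of an oxane (O1, C2–C6). The oxane bears a 2-(4-hydroxyphenyl)ethyl chain at C2 and a 4-hydroxyphenyl ring at C6, so its three stereocentres C2 (S), C4 (R) and C6 (R) form a 1,3,5-array around the ring oxygen. The C2 chain and ring A at C4 are cis (both equatorial in the chair), whereas the C6 aryl group is trans to both and therefore axial, the less stable arrangement at C6. C6 is a benzylic ether para to an oxygen donor, so acid can ionise the C6–O1 bond and return the all-equatorial epimer; C6 has to be set kinetically, late, and must not meet acid afterwards. The C4–C3' bond joins a secondary ring carbon to an arene carbon flanked by two oxygen substituents, and a free 5-methoxyresorcinol nucleophile has two different reactive sites, so making this bond on a preformed ring is the other real difficulty. Without its acyl group ring A is locally symmetric (C1' and C5' are equivalent), which makes late functionalisation at C1' regiochemically unambiguous. The 2'-hydroxychalcone is prone to conjugate addition and flavanone closure, and the phenols need protecting groups that leave without acid. The key step exploits that O1–C2–C3–C4 with ring A on C4 is a latent 1-oxadiene and C5–C6 a latent enol ether: a [4+2] union closes the oxane with ring A already in place, fixes C4 by catalyst control, leaves C2 as an enol ether carbon for cis hydrogenation and C6 at the acetal oxidation level for a late axial arylation.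

## Logic of the disconnections

24 is traced to 23 by cutting five O–Si bonds. All phenols are masked as aryl silyl ethers so that the last step is a buffered fluoride treatment. The demand is that neither acid (C6 ionisation) nor strong base (flavanone closure) is present.

23 is cut at the C1'–C(=O) bond into 18 and 21. The whole cinnamoyl unit then arrives as an acyl donor with its E double bond already in place, and no aldol condensation under hydroxide is needed. The demand is an aryl-metal species at C1' that tolerates silyl ethers and the benzylic ether, and an acyl donor that stops at the ketone. 21 is cut at its C=C bond into 19 and 20.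

18 is traced to 17 by cutting the C1'–I bond. Because C1' and C5' of 17 are equivalent and ring A is by far the most electron-rich arene, the forward halogenation has no regiochemical choice to make.

17 is cut at the C6–aryl bond into 14 and 11. This stereocentre is cut last because, with C2 and C4 already cis and equatorial, the derived oxocarbenium ion is conformationally anchored and axial attack gives the required trans (axial) aryl group kinetically. The demand is a nucleophile and Lewis acid mild enough not to re-ionise the product. 14 is traced to 13 by exchanging the C6–S bond for the C6–OEt bond.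

13 is cut at the aryl–CH2 bond of the side chain into 10 and 11. 10 is traced through 9 to 8 by a one-carbon olefination and an ester-to-aldehyde reduction. These steps convert the ester, which the key step needs as activating group, into the arylethyl chain; they touch no stereocentre.

8 is traced to 7 by removing two hydrogens from C2–C3. In the forward sense hydrogen is delivered to the face opposite the C4 aryl group, which relays C4 to C2 (cis).

7 is cut at O1–C6 and C4–C5 into 5 and 6 (key disconnection). In one sentence: the oxane is closed by a bis(oxazoline)–copper-catalysed inverse-electron-demand hetero-Diels–Alder reaction of 6 with 5, in which ring A already sits on the terminal carbon of the oxadiene. The hindered C4–C3' bond is therefore never made on the ring; it derives from the formyl carbon of a benzaldehyde. The gain is a ring, one catalyst-controlled stereocentre and the correct oxidation levels at C2 and C6 from two achiral, open-chain partners. The demand is sufficient reactivity of an electron-rich, ortho,ortho'-disubstituted heterodiene together with endo and facial control.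

5 is cut at its C=C bond into 3 and 4. 3 is traced through 2 to 1 by two O–Si bonds and two O–CH3 bonds. The chelation-controlled demethylation of 1 fixes the oxygen pattern of ring A (two free OH flanking the future C4 attachment, OMe para) without any electrophilic substitution on the ring.

## Other disconnections considered

Alternative 1: the first plan that comes to mind cuts O1–C6, C5–C6 and C4–C3' at once. In the forward sense this is a Prins cyclisation of the homoallylic alcohol A1 with 19 under BF3·OEt2 or CF3CO2H, the C4 cation being trapped by 5-methoxyresorcinol in a Friedel–Crafts step to give A2. It is very short. However, the chair transition state with an E-oxocarbenium ion places all three substituents equatorial, so A2 would be the C6 epimer of the required series. The axial C6 aryl group could then only be reached by acid equilibration, which cannot be driven toward the less stable isomer. The arene also has two different nucleophilic sites (between the two OH groups, or between OH and OMe), so the C4–C3' regiochemistry is not secured. The chosen plan sets C6 kinetically and never forms the C4–aryl bond on the ring.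

Alternative 2: cut C6–aryl first on a ring that still has a C4 carbonyl. A catalytic asymmetric hetero-Diels–Alder reaction of a 1-methoxy-3-silyloxybutadiene with 3-[4-(triisopropylsilyloxy)phenyl]propanal would give dihydropyranone A3. Conjugate transfer of the aryl group of 11 (for example with [Rh(cod)OH]2 and the arylboronic acid) would add axially and give the 2,6-trans ketone A4. Ring A would then be introduced at C4 through the enol triflate and cross-coupling, followed by hydrogenation, or by aryl addition and ionic deoxygenation. The weakness is structural: in A4 the C2 and C6 substituents lie on opposite faces, so neither face of C4 is distinguished and C4 would form without control. The deoxygenation variant would in addition need acid with the labile C6 centre already in place. The chosen plan reverses the order (C4 first by catalyst, C2 by relay, C6 last).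

Alternative 3: carry a flat 2-pyranone and saturate it late. Cross-coupling of a ring A zinc reagent with 4-bromo-6-methyl-2H-pyran-2-one and chain extension at the 6-methyl group would give pyranone A5. Enantioselective hydrogenation of the 5,6-double bond with Ru(OAc)2[(R)-MeO-BIPHEP], then heterogeneous hydrogenation of the remaining double bond, would give the cis lactone A6, which would join the chosen route after reduction to the lactol. This is attractive because all ring carbons come from a cheap pyranone. The grounds against it are these: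
- Making the hindered ring A–C4 bond by cross-coupling needs a 2,6-dioxygenated aryl metal, whose preparation by directed metalation calls for acetal protecting groups that later need acid or an extra exchange.
- The enantioselective hydrogenation would have to work next to a very large ortho,ortho'-disubstituted aryl group.
- The lactone is one oxidation level above what the C6 arylation needs.

The hetero-Diels–Alder plan sets C4 in the ring-forming step and delivers C6 directly as an acetal.

Key step: step 4

Remark: the choice of the (R,R)-ligand in step 4 rests on the square-planar chelate model of bis(oxazoline) complexes of divalent copper; it affects only the absolute configuration of 7, not the relative one.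

## Route

Step 1
Reactants: 1 2,4,6-trimethoxybenzaldehyde
Product: 2 2,6-dihydroxy-4-methoxybenzaldehyde
Conditions: AlCl3 (6 equiv), PhCl, 90 °C; aq. HCl
Reagents that add atoms: none
Why: Chelation-controlled demethylation: only the two methoxy groups ortho to the formyl group can form the six-membered aluminium chelate that activates O–CH3 cleavage by chloride, so the para ether should survive; this fixes the oxygen pattern of ring A.

Step 2
Reactants: 2 2,6-dihydroxy-4-methoxybenzaldehyde
Product: 3 2,6-bis(TBS-oxy)-4-methoxybenzaldehyde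
Conditions: TBSCl (2.5 equiv), imidazole, DMF, rt
Reagents that add atoms: tert-butyldimethylsilyl chloride, CC(C)(C)[Si](C)(C)Cl
Why: Imidazole-promoted silylation of phenols; aryl TBS ethers should tolerate all later steps and leave under neutral fluoride conditions.

Step 3
Reactants: 3 2,6-bis(TBS-oxy)-4-methoxybenzaldehyde; 4 ethyl 2-oxo-3-(triphenylphosphoranylidene)propanoate
Product: 5 ethyl (E)-4-[2,6-bis(TBS-oxy)-4-methoxyphenyl]-2-oxobut-3-enoate
Conditions: toluene, 100 °C
Reagents that add atoms: none
Why: Wittig olefination with a keto-stabilised ylide under neutral conditions that spare the aryl silyl ethers; the E olefin is the normal outcome with stabilised ylides.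

Step 4
Reactants: 5 ethyl (E)-4-[2,6-bis(TBS-oxy)-4-methoxyphenyl]-2-oxobut-3-enoate; 6 ethyl vinyl ether
Product: 7 ethyl (2S,4S)-4-[2,6-bis(TBS-oxy)-4-methoxyphenyl]-2-ethoxy-3,4-dihydro-2H-pyran-6-carboxylate (2,4-cis)
Conditions: 6 (5 equiv), [Cu((R,R)-t-Bu-box)](OTf)2 (10 mol %; t-Bu-box = 2,2'-isopropylidenebis(4-tert-butyl-2-oxazoline)), 3 Å molecular sieves, THF, −20 to 0 °C
Reagents that add atoms: none
Why: Inverse-electron-demand hetero-Diels–Alder reaction: the α-keto ester of 5 binds divalent copper through both carbonyl oxygens, which lowers the LUMO of the s-cis 1-oxadiene, and 6 adds in a concerted but asynchronous [4+2], its CH2 terminus bonding to the aryl-bearing γ-carbon (C4–C5) and its oxygenated carbon to the ketone oxygen (O1–C6). The closest known reaction type is the bis(oxazoline)–copper-catalysed cycloaddition of γ-aryl and γ-alkyl β,γ-unsaturated α-keto esters with enol ethers. The oxane ring is closed by intermolecular [4+2] cycloaddition, not by cyclisation of a tethered chain, so both ring bonds form in one event and the regiochemistry follows from the polarity of the two partners. C4 is controlled by the catalyst: in the square-planar chelate one tert-butyl group of the (R,R)-ligand covers one face of the oxadiene and 6 approaches the other, which should give 4S in 7 (the R centre of the target once ring numbering and priorities change). The acetal carbon is controlled by the endo preference of the alkoxy group, giving the 2,4-cis adduct; its configuration is erased in step 9, so only C4 must be secured here. The selectivities needed are [4+2] over open-chain Michael-type addition, endo over exo and one enantioface, and two-point binding of the keto ester should secure all three. The ortho silyloxy groups twist ring A out of conjugation with the oxadiene, which reduces its deactivating donor effect but hinders the γ-carbon, and this is the main risk of the step.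

Step 5
Reactants: 7 ethyl (2S,4S)-4-[2,6-bis(TBS-oxy)-4-methoxyphenyl]-2-ethoxy-3,4-dihydro-2H-pyran-6-carboxylate
Product: 8 ethyl (2R,4R,6S)-4-[2,6-bis(TBS-oxy)-4-methoxyphenyl]-6-ethoxyoxane-2-carboxylate (all-cis)
Conditions: H2 (1 atm), Pd/C, EtOAc, rt
Reagents that add atoms: none
Why: Heterogeneous hydrogenation of the trisubstituted enol ether; both hydrogens should be delivered to the face opposite the C4 aryl group and the cis ethoxy group, so the ester ends cis to both and C2 is set by relay from C4.

Step 6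
Reactants: 8 ethyl (2R,4R,6S)-4-[2,6-bis(TBS-oxy)-4-methoxyphenyl]-6-ethoxyoxane-2-carboxylate
Product: 9 (2R,4R,6S)-4-[2,6-bis(TBS-oxy)-4-methoxyphenyl]-6-ethoxyoxane-2-carbaldehyde
Conditions: i-Bu2AlH (1.1 equiv), CH2Cl2, −78 °C; aq. potassium sodium tartrate
Reagents that add atoms: none
Why: Partial reduction of an α-alkoxy ester at low temperature stops at the aldehyde oxidation level; the C2 substituent is already equatorial, so epimerisation α to the aldehyde is not a concern.

Step 7
Reactants: 9 (2R,4R,6S)-4-[2,6-bis(TBS-oxy)-4-methoxyphenyl]-6-ethoxyoxane-2-carbaldehyde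
Product: 10 (2R,4R,6S)-4-[2,6-bis(TBS-oxy)-4-methoxyphenyl]-2-ethenyl-6-ethoxyoxane
Conditions: Ph3PCH3Br, KN(SiMe3)2, THF, 0 °C; then 9, −78 to 0 °C
Reagents that add atoms: methyltriphenylphosphonium bromide, C[P+](c1ccccc1)(c1ccccc1)c1ccccc1.[Br-]
Why: Wittig methylenation with a non-stabilised ylide; the acetal and aryl silyl ethers are inert to it.

Step 8
Reactants: 10 (2R,4R,6S)-4-[2,6-bis(TBS-oxy)-4-methoxyphenyl]-2-ethenyl-6-ethoxyoxane; 11 (4-bromophenoxy)triisopropylsilane
Product: 13 (2S,4R,6S)-4-[2,6-bis(TBS-oxy)-4-methoxyphenyl]-6-ethoxy-2-{2-[4-(TIPS-oxy)phenyl]ethyl}oxane (all-cis), via B-alkyl-9-borabicyclo[3.3.1]nonane 12 (not isolated)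
Conditions: 9-BBN, THF, rt; then 11, PdCl2(dppf), aq. K3PO4, DMF, 50 °C
Reagents that add atoms: none
Why: Anti-Markovnikov hydroboration of the terminal alkene followed by B-alkyl Suzuki–Miyaura coupling builds the arylethyl chain; no stereocentre is touched, and the hindered ring A silyl ethers and the TIPS ether should withstand the aqueous phosphate.

Step 9
Reactants: 13 (2S,4R,6S)-4-[2,6-bis(TBS-oxy)-4-methoxyphenyl]-6-ethoxy-2-{2-[4-(TIPS-oxy)phenyl]ethyl}oxane
Product: 14 (2S,4R)-6-(benzenesulfonyl)-4-[2,6-bis(TBS-oxy)-4-methoxyphenyl]-2-{2-[4-(TIPS-oxy)phenyl]ethyl}oxane (mixture of C6 anomers)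
Conditions: PhSO2H, CaCl2, CH2Cl2, rt
Reagents that add atoms: benzenesulfinic acid, OS(=O)c1ccccc1
Why: Acid-promoted acetal exchange through the cyclic oxocarbenium ion (formation of a 2-benzenesulfonyl cyclic ether); the sulfinate is a leaving group that a mild zinc Lewis acid can ionise, and the anomeric mixture is immaterial because both anomers give the same cation.

Step 10
Reactants: 14 (2S,4R)-6-(benzenesulfonyl)-4-[2,6-bis(TBS-oxy)-4-methoxyphenyl]-2-{2-[4-(TIPS-oxy)phenyl]ethyl}oxane; 11 (4-bromophenoxy)triisopropylsilane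
Product: 17 (2S,4R,6R)-4-[2,6-bis(TBS-oxy)-4-methoxyphenyl]-2-{2-[4-(TIPS-oxy)phenyl]ethyl}-6-[4-(TIPS-oxy)phenyl]oxane (2,4-cis-2,6-trans), via arylmagnesium bromide 15 (not isolated), via arylzinc bromide 16 (not isolated)
Conditions: 11, Mg, THF; ZnBr2, THF, 0 °C to rt; then 14, THF, rt
Reagents that add atoms: none
Why: Substitution of a 2-benzenesulfonyl cyclic ether by an arylzinc reagent: the zinc halide ionises the sulfone to the oxocarbenium ion, whose half-chair keeps the C2 and C4 substituents pseudo-equatorial, and the aryl group is delivered along the axial trajectory through a chair-like transition state. The new C6 aryl group should therefore be axial and trans to both other substituents (6R), under kinetic control and without a strong Lewis acid that could re-ionise the product.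

Step 11
Reactants: 17 (2S,4R,6R)-4-[2,6-bis(TBS-oxy)-4-methoxyphenyl]-2-{2-[4-(TIPS-oxy)phenyl]ethyl}-6-[4-(TIPS-oxy)phenyl]oxane
Product: 18 (2S,4R,6R)-4-[2,6-bis(TBS-oxy)-3-iodo-4-methoxyphenyl]-2-{2-[4-(TIPS-oxy)phenyl]ethyl}-6-[4-(TIPS-oxy)phenyl]oxane
Conditions: N-iodosuccinimide (1.0 equiv), MeCN, 0 °C to rt, dark
Reagents that add atoms: N-iodosuccinimide, O=C1CCC(=O)N1I
Why: Electrophilic aromatic iodination; the trioxygenated ring A is far more nucleophilic than the two mono-oxygenated rings, and its two free positions are constitutionally equivalent, so a single mono-iodide is expected without added acid.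

Step 12
Reactants: 19 4-(TBS-oxy)benzaldehyde; 20 N-methoxy-N-methyl-2-(triphenylphosphoranylidene)acetamide
Product: 21 (E)-3-[4-(TBS-oxy)phenyl]-N-methoxy-N-methylprop-2-enamide
Conditions: CH2Cl2, rt
Reagents that add atoms: none
Why: Wittig olefination with an amide-stabilised ylide under neutral conditions gives the E-cinnamoyl N-methoxy-N-methylamide without exposing the aryl silyl ether to base.

Step 13
Reactants: 18 (2S,4R,6R)-4-[2,6-bis(TBS-oxy)-3-iodo-4-methoxyphenyl]-2-{2-[4-(TIPS-oxy)phenyl]ethyl}-6-[4-(TIPS-oxy)phenyl]oxane; 21 (E)-3-[4-(TBS-oxy)phenyl]-N-methoxy-N-methylprop-2-enamide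
Product: 23 (E)-1-{2,4-bis(TBS-oxy)-6-methoxy-3-[(2S,4R,6R)-2-{2-[4-(TIPS-oxy)phenyl]ethyl}-6-[4-(TIPS-oxy)phenyl]oxan-4-yl]phenyl}-3-[4-(TBS-oxy)phenyl]prop-2-en-1-one, via ring-A arylmagnesium chloride 22 (not isolated)
Conditions: i-PrMgCl·LiCl, THF, −20 to 0 °C; then 21, 0 °C to rt; aq. NH4Cl
Reagents that add atoms: none
Why: Iodine–magnesium exchange, assisted by the ortho methoxy group, gives an arylmagnesium species that, unlike the aryllithium, should not undergo ortho oxygen-to-carbon silyl migration. Acylation by the N-methoxy-N-methylamide (Weinreb ketone synthesis) stops at the ketone and delivers the E-enone intact.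

Step 14
Reactants: 23 (E)-1-{2,4-bis(TBS-oxy)-6-methoxy-3-[(2S,4R,6R)-2-{2-[4-(TIPS-oxy)phenyl]ethyl}-6-[4-(TIPS-oxy)phenyl]oxan-4-yl]phenyl}-3-[4-(TBS-oxy)phenyl]prop-2-en-1-one
Product: 24 (E)-1-{2,4-dihydroxy-3-[(2S,4R,6R)-2-[2-(4-hydroxyphenyl)ethyl]-6-(4-hydroxyphenyl)oxan-4-yl]-6-methoxyphenyl}-3-(4-hydroxyphenyl)prop-2-en-1-one (CNP0215517.2)
Conditions: Bu4NF (6 equiv), AcOH (6 equiv), THF, 0 °C to rt
Reagents that add atoms: none
Why: Fluoride cleavage of five aryl silyl ethers, buffered with acetic acid so that neither strong base (flavanone closure of the 2'-hydroxychalcone) nor acid (ionisation at C6) is present; no stereocentre is touched.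

## Compound list

1 | 2,4,6-trimethoxybenzaldehyde | COc1cc(OC)c(C=O)c(OC)c1 | starting material
2 | 2,6-dihydroxy-4-methoxybenzaldehyde | COc1cc(O)c(C=O)c(O)c1 | intermediate
3 | 2,6-bis(TBS-oxy)-4-methoxybenzaldehyde | COc1cc(O[Si](C)(C)C(C)(C)C)c(C=O)c(O[Si](C)(C)C(C)(C)C)c1 | intermediate
4 | ethyl 2-oxo-3-(triphenylphosphoranylidene)propanoate | CCOC(=O)C(=O)C=P(c1ccccc1)(c1ccccc1)c1ccccc1 | starting material
5 | ethyl (E)-4-[2,6-bis(TBS-oxy)-4-methoxyphenyl]-2-oxobut-3-enoate | COc1cc(O[Si](C)(C)C(C)(C)C)c(/C=C/C(=O)C(=O)OCC)c(O[Si](C)(C)C(C)(C)C)c1 | intermediate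
6 | ethyl vinyl ether | C=COCC | starting material
7 | ethyl (2S,4S)-4-[2,6-bis(TBS-oxy)-4-methoxyphenyl]-2-ethoxy-3,4-dihydro-2H-pyran-6-carboxylate | COc1cc(O[Si](C)(C)C(C)(C)C)c([C@@H]2C=C(C(=O)OCC)O[C@H](OCC)C2)c(O[Si](C)(C)C(C)(C)C)c1 | intermediate
8 | ethyl (2R,4R,6S)-4-[2,6-bis(TBS-oxy)-4-methoxyphenyl]-6-ethoxyoxane-2-carboxylate | COc1cc(O[Si](C)(C)C(C)(C)C)c([C@@H]2C[C@H](C(=O)OCC)O[C@H](OCC)C2)c(O[Si](C)(C)C(C)(C)C)c1 | intermediate
9 | (2R,4R,6S)-4-[2,6-bis(TBS-oxy)-4-methoxyphenyl]-6-ethoxyoxane-2-carbaldehyde | COc1cc(O[Si](C)(C)C(C)(C)C)c([C@@H]2C[C@H](C=O)O[C@H](OCC)C2)c(O[Si](C)(C)C(C)(C)C)c1 | intermediate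
10 | (2R,4R,6S)-4-[2,6-bis(TBS-oxy)-4-methoxyphenyl]-2-ethenyl-6-ethoxyoxane | COc1cc(O[Si](C)(C)C(C)(C)C)c([C@@H]2C[C@H](C=C)O[C@H](OCC)C2)c(O[Si](C)(C)C(C)(C)C)c1 | intermediate
11 | (4-bromophenoxy)triisopropylsilane | Brc1ccc(O[Si](C(C)C)(C(C)C)C(C)C)cc1 | starting material
12 | 9-{2-[(2S,4R,6S)-4-[2,6-bis(TBS-oxy)-4-methoxyphenyl]-6-ethoxyoxan-2-yl]ethyl}-9-borabicyclo[3.3.1]nonane | COc1cc(O[Si](C)(C)C(C)(C)C)c([C@@H]2C[C@H](CCB3C4CCCC3CCC4)O[C@H](OCC)C2)c(O[Si](C)(C)C(C)(C)C)c1 | intermediate
13 | (2S,4R,6S)-4-[2,6-bis(TBS-oxy)-4-methoxyphenyl]-6-ethoxy-2-{2-[4-(TIPS-oxy)phenyl]ethyl}oxane | COc1cc(O[Si](C)(C)C(C)(C)C)c([C@@H]2C[C@H](CCc3ccc(O[Si](C(C)C)(C(C)C)C(C)C)cc3)O[C@H](OCC)C2)c(O[Si](C)(C)C(C)(C)C)c1 | intermediate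
14 | (2S,4R)-6-(benzenesulfonyl)-4-[2,6-bis(TBS-oxy)-4-methoxyphenyl]-2-{2-[4-(TIPS-oxy)phenyl]ethyl}oxane, mixture of C6 anomers | COc1cc(O[Si](C)(C)C(C)(C)C)c([C@@H]2C[C@H](CCc3ccc(O[Si](C(C)C)(C(C)C)C(C)C)cc3)OC(S(=O)(=O)c3ccccc3)C2)c(O[Si](C)(C)C(C)(C)C)c1 | intermediate
15 | [4-(TIPS-oxy)phenyl]magnesium bromide | Br[Mg]c1ccc(O[Si](C(C)C)(C(C)C)C(C)C)cc1 | intermediate
16 | [4-(TIPS-oxy)phenyl]zinc bromide | Br[Zn]c1ccc(O[Si](C(C)C)(C(C)C)C(C)C)cc1 | intermediate
17 | (2S,4R,6R)-4-[2,6-bis(TBS-oxy)-4-methoxyphenyl]-2-{2-[4-(TIPS-oxy)phenyl]ethyl}-6-[4-(TIPS-oxy)phenyl]oxane | COc1cc(O[Si](C)(C)C(C)(C)C)c([C@@H]2C[C@H](CCc3ccc(O[Si](C(C)C)(C(C)C)C(C)C)cc3)O[C@@H](c3ccc(O[Si](C(C)C)(C(C)C)C(C)C)cc3)C2)c(O[Si](C)(C)C(C)(C)C)c1 | intermediate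
18 | (2S,4R,6R)-4-[2,6-bis(TBS-oxy)-3-iodo-4-methoxyphenyl]-2-{2-[4-(TIPS-oxy)phenyl]ethyl}-6-[4-(TIPS-oxy)phenyl]oxane | COc1cc(O[Si](C)(C)C(C)(C)C)c([C@@H]2C[C@H](CCc3ccc(O[Si](C(C)C)(C(C)C)C(C)C)cc3)O[C@@H](c3ccc(O[Si](C(C)C)(C(C)C)C(C)C)cc3)C2)c(O[Si](C)(C)C(C)(C)C)c1I | intermediate
19 | 4-(TBS-oxy)benzaldehyde | O=Cc1ccc(O[Si](C)(C)C(C)(C)C)cc1 | starting material
20 | N-methoxy-N-methyl-2-(triphenylphosphoranylidene)acetamide | CON(C)C(=O)C=P(c1ccccc1)(c1ccccc1)c1ccccc1 | starting material
21 | (E)-3-[4-(TBS-oxy)phenyl]-N-methoxy-N-methylprop-2-enamide | CON(C)C(=O)/C=C/c1ccc(O[Si](C)(C)C(C)(C)C)cc1 | intermediate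
22 | {2,4-bis(TBS-oxy)-6-methoxy-3-[(2S,4R,6R)-2-{2-[4-(TIPS-oxy)phenyl]ethyl}-6-[4-(TIPS-oxy)phenyl]oxan-4-yl]phenyl}magnesium chloride | COc1cc(O[Si](C)(C)C(C)(C)C)c([C@@H]2C[C@H](CCc3ccc(O[Si](C(C)C)(C(C)C)C(C)C)cc3)O[C@@H](c3ccc(O[Si](C(C)C)(C(C)C)C(C)C)cc3)C2)c(O[Si](C)(C)C(C)(C)C)c1[Mg]Cl | intermediate
23 | (E)-1-{2,4-bis(TBS-oxy)-6-methoxy-3-[(2S,4R,6R)-2-{2-[4-(TIPS-oxy)phenyl]ethyl}-6-[4-(TIPS-oxy)phenyl]oxan-4-yl]phenyl}-3-[4-(TBS-oxy)phenyl]prop-2-en-1-one | COc1cc(O[Si](C)(C)C(C)(C)C)c([C@@H]2C[C@H](CCc3ccc(O[Si](C(C)C)(C(C)C)C(C)C)cc3)O[C@@H](c3ccc(O[Si](C(C)C)(C(C)C)C(C)C)cc3)C2)c(O[Si](C)(C)C(C)(C)C)c1C(=O)/C=C/c1ccc(O[Si](C)(C)C(C)(C)C)cc1 | intermediate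
24 | (E)-1-{2,4-dihydroxy-3-[(2S,4R,6R)-2-[2-(4-hydroxyphenyl)ethyl]-6-(4-hydroxyphenyl)oxan-4-yl]-6-methoxyphenyl}-3-(4-hydroxyphenyl)prop-2-en-1-one | COc1cc(O)c([C@@H]2C[C@H](CCc3ccc(O)cc3)O[C@@H](c3ccc(O)cc3)C2)c(O)c1C(=O)/C=C/c1ccc(O)cc1 | target

## Step count and risks

Total: 14 steps. Longest linear sequence: 13 steps (steps 1–11, 13 and 14, from 1); step 12 is a one-step side branch.

Least certain steps:

Step 4 (key step). The cycloaddition may be slow because the two ortho silyloxy groups shield the γ-carbon and ring A keeps some donor character; a slow [4+2] would let cationic oligomerisation of the enol ether compete, and reaction through a one-point-bound substrate would erode endo and facial selectivity. The fallback builds the same 1,5-oxygenated chain stepwise by iminium catalysis and brings the arylethyl chain in with the nucleophile. It sets out from 3. A Wittig reaction with (triphenylphosphoranylidene)acetaldehyde would give (E)-3-[2,6-bis(TBS-oxy)-4-methoxyphenyl]prop-2-enal F1. Commercial 4-(4-hydroxyphenyl)butan-2-one would be silylated (TIPSCl, imidazole) to 4-[4-(TIPS-oxy)phenyl]butan-2-one F2 and converted with LiN(i-Pr)2 and Me3SiCl at −78 °C into the kinetic enol ether trimethyl({4-[4-(TIPS-oxy)phenyl]but-1-en-2-yl}oxy)silane F3. A Mukaiyama–Michael addition of F3 to F1 under a chiral 5-benzyl-2-tert-butyl-3-methylimidazolidin-4-one salt (the enantiomer that shields the required face) should give (3S)-3-[2,6-bis(TBS-oxy)-4-methoxyphenyl]-5-oxo-7-[4-(TIPS-oxy)phenyl]heptanal F4. Cyclodehydration with EtOH, HC(OEt)3 and pyridinium p-toluenesulfonate would give (4S)-4-[2,6-bis(TBS-oxy)-4-methoxyphenyl]-2-ethoxy-6-{2-[4-(TIPS-oxy)phenyl]ethyl}-3,4-dihydro-2H-pyran F5. Hydrogenation (H2, Pd/C) from the face opposite ring A should give 13 together with its C6 epimer (2S,4R,6R)-4-[2,6-bis(TBS-oxy)-4-methoxyphenyl]-6-ethoxy-2-{2-[4-(TIPS-oxy)phenyl]ethyl}oxane F6. Both are converted under the conditions of step 9, so the fallback comes back to the route at 14 and also bypasses steps 5–8.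

Step 10. The zinc Lewis acid may re-ionise the benzylic C6–O1 bond of the product, which would equilibrate C6 toward the all-equatorial epimer, or the facial preference of the oxocarbenium ion may be incomplete. The fallback inverts the polarity at C6 and relies on stereoretentive coupling instead of cation capture. It sets out from 14. Reductive lithiation with lithium 4,4'-di-tert-butylbiphenylide in THF at −78 °C should give the axial anomeric organolithium (2S,4S,6S)-4-[2,6-bis(TBS-oxy)-4-methoxyphenyl]-6-lithio-2-{2-[4-(TIPS-oxy)phenyl]ethyl}oxane F7. Trapping with Bu3SnCl, with retention, should give the axial stannane (2S,4R,6S)-4-[2,6-bis(TBS-oxy)-4-methoxyphenyl]-2-{2-[4-(TIPS-oxy)phenyl]ethyl}-6-(tributylstannyl)oxane F8. A stereoretentive Stille coupling of F8 with (4-iodophenoxy)triisopropylsilane (Pd2(dba)3, JackiePhos, CuCl, KF, dioxane) would come back to the route at 17. Any aryl silyl ether lost to fluoride in that coupling would be restored by silylation before step 11.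

Step 13. Iodine–magnesium exchange on the electron-rich, doubly ortho-substituted iodide may be slow, and the hindered arylmagnesium may transfer to the amide sluggishly, so that protonation back to 17 or conjugate addition competes. The fallback replaces the organomagnesium chemistry by an acylpalladium pathway. It sets out from 18: a carbonylative Heck reaction with CO (1 atm) and commercial 4-(TBS-oxy)styrene (Pd(OAc)2, 1,3-bis(diphenylphosphino)propane, Et3N, dioxane, 100 °C) would come back to the route at 23. This fallback makes no compound outside the list (F0).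

Step 3. Olefination of the hindered, electron-rich aldehyde by the doubly stabilised ylide may be slow, and prolonged heating invites silyl loss and ylide decomposition. The fallback uses an aldol addition and elimination in place of the phosphorus ylide. It sets out from 3. Ethyl pyruvate would be converted with Me3SiCl and Et3N into ethyl 2-(trimethylsilyloxy)prop-2-enoate F9. A Mukaiyama aldol addition of F9 to 3 with BF3·OEt2 at −78 °C should give racemic ethyl 4-[2,6-bis(TBS-oxy)-4-methoxyphenyl]-4-hydroxy-2-oxobutanoate F10. F10 should lose water readily at its electron-rich benzylic position (catalytic pyridinium p-toluenesulfonate, toluene, 60 °C) and come back to the route at 5.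

## Further compounds

F1 | step 4 | (E)-3-[2,6-bis(TBS-oxy)-4-methoxyphenyl]prop-2-enal | COc1cc(O[Si](C)(C)C(C)(C)C)c(/C=C/C=O)c(O[Si](C)(C)C(C)(C)C)c1
F2 | step 4 | 4-[4-(TIPS-oxy)phenyl]butan-2-one | CC(=O)CCc1ccc(O[Si](C(C)C)(C(C)C)C(C)C)cc1
F3 | step 4 | trimethyl({4-[4-(TIPS-oxy)phenyl]but-1-en-2-yl}oxy)silane | C=C(O[Si](C)(C)C)CCc1ccc(O[Si](C(C)C)(C(C)C)C(C)C)cc1
F4 | step 4 | (3S)-3-[2,6-bis(TBS-oxy)-4-methoxyphenyl]-5-oxo-7-[4-(TIPS-oxy)phenyl]heptanal | COc1cc(O[Si](C)(C)C(C)(C)C)c([C@@H](CC=O)CC(=O)CCc2ccc(O[Si](C(C)C)(C(C)C)C(C)C)cc2)c(O[Si](C)(C)C(C)(C)C)c1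
F5 | step 4 | (4S)-4-[2,6-bis(TBS-oxy)-4-methoxyphenyl]-2-ethoxy-6-{2-[4-(TIPS-oxy)phenyl]ethyl}-3,4-dihydro-2H-pyran, mixture of acetal epimers | COc1cc(O[Si](C)(C)C(C)(C)C)c([C@@H]2C=C(CCc3ccc(O[Si](C(C)C)(C(C)C)C(C)C)cc3)OC(OCC)C2)c(O[Si](C)(C)C(C)(C)C)c1
F6 | step 4 | (2S,4R,6R)-4-[2,6-bis(TBS-oxy)-4-methoxyphenyl]-6-ethoxy-2-{2-[4-(TIPS-oxy)phenyl]ethyl}oxane | COc1cc(O[Si](C)(C)C(C)(C)C)c([C@@H]2C[C@H](CCc3ccc(O[Si](C(C)C)(C(C)C)C(C)C)cc3)O[C@@H](OCC)C2)c(O[Si](C)(C)C(C)(C)C)c1
F7 | step 10 | (2S,4S,6S)-4-[2,6-bis(TBS-oxy)-4-methoxyphenyl]-6-lithio-2-{2-[4-(TIPS-oxy)phenyl]ethyl}oxane (lithium axial) | COc1cc(O[Si](C)(C)C(C)(C)C)c([C@@H]2C[C@H](CCc3ccc(O[Si](C(C)C)(C(C)C)C(C)C)cc3)O[C@@H]([Li])C2)c(O[Si](C)(C)C(C)(C)C)c1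
F8 | step 10 | (2S,4R,6S)-4-[2,6-bis(TBS-oxy)-4-methoxyphenyl]-2-{2-[4-(TIPS-oxy)phenyl]ethyl}-6-(tributylstannyl)oxane (stannyl group axial) | COc1cc(O[Si](C)(C)C(C)(C)C)c([C@@H]2C[C@H](CCc3ccc(O[Si](C(C)C)(C(C)C)C(C)C)cc3)O[C@@H]([Sn](CCCC)(CCCC)CCCC)C2)c(O[Si](C)(C)C(C)(C)C)c1
F0 | step 13 | none | none
F9 | step 3 | ethyl 2-(trimethylsilyloxy)prop-2-enoate | C=C(O[Si](C)(C)C)C(=O)OCC
F10 | step 3 | ethyl 4-[2,6-bis(TBS-oxy)-4-methoxyphenyl]-4-hydroxy-2-oxobutanoate (racemic) | COc1cc(O[Si](C)(C)C(C)(C)C)c(C(O)CC(=O)C(=O)OCC)c(O[Si](C)(C)C(C)(C)C)c1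
A1 | alternative 1 | (3S)-1-[4-(TIPS-oxy)phenyl]hex-5-en-3-ol | C=CC[C@H](CCc1ccc(O[Si](C(C)C)(C(C)C)C(C)C)cc1)O
A2 | alternative 1 | (2S,4R,6S)-6-[4-(TBS-oxy)phenyl]-4-(2,6-dihydroxy-4-methoxyphenyl)-2-{2-[4-(TIPS-oxy)phenyl]ethyl}oxane (all-cis) | COc1cc(O)c([C@@H]2C[C@H](CCc3ccc(O[Si](C(C)C)(C(C)C)C(C)C)cc3)O[C@H](c3ccc(O[Si](C)(C)C(C)(C)C)cc3)C2)c(O)c1
A3 | alternative 2 | (2S)-2-{2-[4-(TIPS-oxy)phenyl]ethyl}-2,3-dihydro-4H-pyran-4-one | O=C1C[C@H](CCc2ccc(O[Si](C(C)C)(C(C)C)C(C)C)cc2)OC=C1
A4 | alternative 2 | (2S,6R)-2-{2-[4-(TIPS-oxy)phenyl]ethyl}-6-[4-(TIPS-oxy)phenyl]oxan-4-one (2,6-trans) | O=C1C[C@H](CCc2ccc(O[Si](C(C)C)(C(C)C)C(C)C)cc2)O[C@@H](c2ccc(O[Si](C(C)C)(C(C)C)C(C)C)cc2)C1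
A5 | alternative 3 | 4-[2,6-bis(methoxymethoxy)-4-methoxyphenyl]-6-{2-[4-(TIPS-oxy)phenyl]ethyl}-2H-pyran-2-one | COCOc1cc(OC)cc(OCOC)c1C1=CC(=O)OC(CCc2ccc(O[Si](C(C)C)(C(C)C)C(C)C)cc2)=C1
A6 | alternative 3 | (4R,6S)-4-[2,6-bis(methoxymethoxy)-4-methoxyphenyl]-6-{2-[4-(TIPS-oxy)phenyl]ethyl}oxan-2-one (4,6-cis) | COCOc1cc(OC)cc(OCOC)c1[C@@H]1C[C@H](CCc2ccc(O[Si](C(C)C)(C(C)C)C(C)C)cc2)OC(=O)C1
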